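Compound numbers used throughout: 1 orcinol; 2 2,4-dihydroxy-6-methylbenzaldehyde; 3 6-methylbenzene-1,2,4-triol; 4 3-methylbut-2-enoic acid; 5 the catechol chromanone; 6 its 6-O-methoxymethyl ether; 7 3,5-dibromoanisole; 8 the silylated dibromide; 9 the diaryl ether bromide; 10 its pinacol boronate; 11 the silyl phenol; 12 the silyl triflate; 13 1,1-dimethoxyethene; 14 the aryne; 15 the benzocyclobutenone acetal; 16 its dilithio derivative; 17 the formylated acetal; 18 the benzocyclobutenone phenol; 19 the quinoid ketene; 20 3-O-methylmollicellin B; 21 mollicellin B.

## Analysis of the target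

Mollicellin B 21 is a tetracyclic depsidone in which ring A (the arene with the formyl group) and ring B (the arene with one free CH) are joined by an ether oxygen and by an ester, which together close the seven-membered lactone ring C, and in which ring B is fused to ring D, a 2,2-dimethyl-2,3-dihydropyran-4-one. Ring A is numbered as in the parent depsidone: C1 (methyl), C2 (H), C3 (hydroxyl), C4 (formyl), C4a (ether oxygen) and C11a, which carries the lactone carbonyl C11. Ring B and ring D keep chromanone locants with a prime: C5′ (methyl), C6′ (ester oxygen), C7′ (ether oxygen), C8′ (H), C4′ (ketone) and C2′ (two methyl groups). There is no stereocentre, since C2′ bears two identical groups, so no stereochemical relation has to be set or kept. The sensitive groups are the salicylaldehyde unit of ring A, the aryl ester of ring C and the β-aryloxy ketone of ring D, which strong base opens by elimination; in the open precursors a phenoxide at O6′ could also shift ring A from O7′ to O6′ (Smiles migration), because C4a lies between two carbonyl-bearing carbons. The difficulty is the density of substitution: each arene has five substituents, the ester joins a benzoyl carbon and a phenol oxygen that both have two ortho neighbours, the two adjacent oxygens of ring B must be told apart, and the formyl group sits between two oxygens, where electrophilic substitution of such a ring does not go. The strategy rests on ring A: C11 and the methyl carbon are bonded to the adjacent ring carbons C11a and C1, so both can arrive together as the two carbons of a ketene acetal added across an aryne bond C1≡C11a, with the aryloxy group on C4a deciding the orientation, and opening of the resulting four-membered ring then makes the ester and the methyl group in one event.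

## Retrosynthetic reasoning

**21 from 20.** The last bond cut is O–CH3 at C3. The oxygen is kept as a methyl ether because a free phenol would quench the aryne and the aryllithium, and because the methoxy group is one of the two oxygens that steer metalation to C4. Beside the C4 aldehyde it is the one ether that a chelating Lewis acid removes selectively, so the forward step only has to spare the lactone.

**20 from 18 (through 19).** The ester bond C11–O6′ is cut and C11 is joined instead to the C1 methyl carbon, which gives the benzocyclobutenone 18. This turns the most hindered bond of the target into one that forms by itself: ring opening of 18 gives ketene 19 with its carbonyl carbon held beside the C6′ hydroxyl, and the same event produces the C1 methyl group. The forward reaction must run without base, so that no phenoxide of 18 can trigger the aryl migration.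

**18 from 17.** The ketone of the four-membered ring and the C6′ hydroxyl are both masked as acetals (dimethyl acetal and methoxymethyl ether), so one acid treatment frees them together. A methoxymethyl ether is preferred to a benzyl ether because it has no benzylic protons for the alkyllithium of step 10 and needs no hydrogenation beside an aryl aldehyde.

**17 from 15.** The C4–CHO bond is cut, and the forward step is a metalation. Electrophilic formylation of ring A would go to C2, para to the ether oxygen, whereas lithiation selects C4 because it is the only ring A carbon with an oxygen on each side. The step is placed this late because a C4 substituent present before the ether coupling would put two ortho groups around the carbon to be coupled. 15 is the one intermediate after the union that has neither bromide, triflate nor ester, and its ketone must be held as the enolate while the aryl anion is made.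

**15 from 12 and 13 (through 14).** The C1–CH2 and C11a–C(acetal) bonds are cut together. This disconnection removes both carbon substituents beside the ether in one step and leaves an arene, 12, whose remaining substituents are only oxygen and silicon. The forward reaction must place the CH2 end of 13 on C1 and the acetal carbon on C11a.

**12 from 11, and 11 from 9 (through 10).** The triflate comes from the phenol and the phenol from an aryl bromide by borylation and oxidation. Bringing the oxygen in through a bromide lets ring A start as a symmetrical dibromide, and the sequence uses only palladium catalysis and peroxide, which the ketone tolerates.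

**9 from 6 and 8.** The diaryl ether is cut on the ring A side (C4a–O). Both rings naturally carry oxygen at the linking carbon, so one must come as a halide. Ring A is chosen because 8 is symmetrical: the coupling has no regiochemical question and the second bromine remains as the handle for the triflate oxygen. The silyl group is already in 8 because it needs organolithium chemistry, which cannot be used once the ring D ketone is present; the price is a coupling next to silicon.

**8 from 7.** The C–Si bond is cut at the carbon between the two bromines, the most acidic position of 7, which puts silicon exactly between the two future oxygens.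

**6 from 5.** The two neighbouring hydroxyls of 5 differ in that the C7′ one is conjugated with the ketone. Alkylation of the other one through the dianion gives 6 in one step.

**5 from 3 and 4.** Ring D is cut at the aryl–C4′ bond and at O1′–C2′, which corresponds to acylation and conjugate addition of a phenol with acid 4. This delivers the ring directly at the ketone oxidation level.

**3 from 2, and 2 from 1.** The C6′ oxygen is traced back to a formyl group (aryl migration to oxygen) and that to symmetrical orcinol 1. Its two equivalent positions beside the methyl group fix the new substituent between methyl and hydroxyl.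

## Alternatives that were turned down

Alternative 1: The bond cut is the aryl–oxygen bond of the lactone on ring B. The precursor A2 is a diaryl ether acid whose ring B still lacks the ester oxygen and ring D; in full it is 3-formyl-2-(3-hydroxy-5-methylphenoxy)-4-methoxy-6-methylbenzoic acid A2 and it would be closed oxidatively.
- **Forward key step:** in A2 a hypervalent iodine oxidant of the diacetate type would oxidise the ring B phenol, the tethered carboxylate would add to the free carbon para to the hydroxyl, and tautomerisation would give 7-hydroxy-3-methoxy-1,9-dimethyl-11-oxo-11H-dibenzo[b,e][1,4]dioxepine-4-carbaldehyde A1 as the tricyclic lactone.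
- **For it:** A2 needs no prefunctionalisation of ring B for the C–O bond and carries the formyl group from the start, so ring A never has to be formylated late. On this point it is stronger than the chosen route, which needs a metalation on an advanced intermediate.
- **Against it:** A1 has no ring D. Adding it means a Friedel–Crafts acylation between the hydroxyl and the methyl group of ring B, in strong acid, on a molecule with an aryl ester and an aldehyde, with the other ortho position competing. The oxidation product is a hydroquinone monoester that is more easily oxidised than A2 and the electron-rich aldehyde ring is exposed to the oxidant.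
- **Comparison:** the chosen strategy brings ring D in on a small triol, where strong acid does no harm, and forms the ester without any oxidant. Alternative 1 reaches the tricyclic core in fewer steps, but the unsolved annulation outweighs that.

Alternative 2: Ring B itself is disconnected. The precursor A4 is a 3-aryloxycyclobutenone with a tertiary hydroxyl and an isopropenyl group on its sp3 carbon; in full it is methyl 2-{[4-hydroxy-3-oxo-4-(prop-1-en-2-yl)cyclobut-1-en-1-yl]oxy}-4-methoxy-6-methylbenzoate A4 and it would be opened thermally.
- **Forward key step:** heating A4 would open the four-membered ring to a dienylketene, which closes by bonding the ketene carbon to the alkene CH2 and tautomerises to methyl 2-(2,5-dihydroxy-3-methylphenoxy)-4-methoxy-6-methylbenzoate A3 as a hydroquinone.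
- **For it:** every substituent of ring B is placed by the connectivity of the small ring. The ether oxygen is attached by addition–elimination of a phenol to a cyclobutenedione, not by a copper coupling next to a silyl group; on this point it is stronger than step 6 of the chosen route.
- **Against it:** A3 is far from the target. Ring D is missing, with the same acylation problem as in Alternative 1. The two hydroquinone hydroxyls must be distinguished and kept from oxidation. The ester is a methyl benzoate with two ortho substituents that must be saponified and closed onto a hindered phenol. Ring A still has no formyl group. Making A4 also needs an isopropenyl organometallic to add to one carbonyl of an unsymmetrical cyclobutenedione in the presence of the benzoate.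
- **Comparison:** both routes use the strain of a four-membered ring. Alternative 2 spends it on ring B, which simple phenol chemistry supplies, the chosen route on the hindered ester. After A3 at least five further operations would remain.

Alternative 3: Ring D is cut at O1′–C2′ and C3′–C4′. The two components are the benzyl alcohol A6 and the alkene A7; in full they are 5-(benzyloxy)-2-(hydroxymethyl)-3-methylphenol A6 and 2-methylpropene A7 as the two-carbon partner.
- **Forward key step:** heating A6 with A7 would eliminate water to an ortho-quinone methide, which adds the alkene in a hetero-Diels–Alder reaction, oxygen bonding to the more substituted carbon, to give 7-(benzyloxy)-2,2,5-trimethylchroman A5 as the bicyclic product.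
- **For it:** the ring fusion is fixed by the position of the hydroxymethyl group, with no choice between ring carbons as in the acylation of triol 3; on this point it is stronger. It is atom-economic and needs no strong acid.
- **Against it:** A5 is a chroman, so the C4′ methylene must later be oxidised to the ketone in the presence of aryl methyl groups. A5 has no oxygen at C6′, so ring B must later be hydroxylated between the methyl group and the C7′ oxygen. A7 is a gas and must be held under pressure at high temperature.
- **Comparison:** the step is spent on a ring that 3 and 4 give in one step at the correct oxidation level, while ring C and ring A stay untouched. The chosen strategy puts its one uncertain step on the bonds that are hard to make.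

Key step: step 9

Remark: 1,1-dimethoxyethene 13 is taken to be a purchasable reagent.

## Route

Step 1
Reactants: 1 orcinol (5-methylbenzene-1,3-diol)
Product: 2 2,4-dihydroxy-6-methylbenzaldehyde
Conditions: POCl3, DMF, MeCN, 0 °C → rt; then H2O, 50 °C
Reagents that add atoms: N,N-dimethylformamide CN(C)C=O (formyl carbon); water O (formyl oxygen)
Why: Vilsmeier–Haack formylation; orcinol reacts at the carbon para to one hydroxyl and next to the methyl group (two equivalent positions), and the iminium salt is hydrolysed on work-up. The minor isomer formylated between the hydroxyls should be removable by crystallisation.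

Step 2
Reactants: 2 2,4-dihydroxy-6-methylbenzaldehyde
Product: 3 6-methylbenzene-1,2,4-triol
Conditions: H2O2 (30% aq), NaOH (aq), 0 °C → rt, under N2; then HCl (aq), degassed work-up
Reagents that add atoms: hydrogen peroxide OO
Why: Dakin oxidation; hydroperoxide adds to the aldehyde, the electron-rich aryl group migrates to oxygen (fast with ortho and para hydroxyls) and the formate ester is hydrolysed in the flask. The triol is air-sensitive and should be used crude in step 3.

Step 3
Reactants: 3 6-methylbenzene-1,2,4-triol; 4 3-methylbut-2-enoic acid
Product: 5 6,7-dihydroxy-2,2,5-trimethylchroman-4-one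
Conditions: P2O5/MeSO3H (1:10 w/w), 70 °C, N2
Reagents that add atoms: none
Why: Friedel–Crafts acylation followed by intramolecular oxa-Michael addition, the usual one-pot route from a phenol and this acid to a 2,2-dimethylchroman-4-one. Acylation is expected at the ring carbon of 3 between the methyl group and the isolated hydroxyl (para to a second hydroxyl, the same preference orcinol shows in step 1), and only that isolated hydroxyl is placed to close the pyranone.

Step 4
Reactants: 5 6,7-dihydroxy-2,2,5-trimethylchroman-4-one
Product: 6 7-hydroxy-6-(methoxymethoxy)-2,2,5-trimethylchroman-4-one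
Conditions: NaH (2.1 equiv), DMF, 0 °C; MOMCl (1.0 equiv), 0 °C → rt; aq NH4Cl
Reagents that add atoms: chloromethyl methyl ether COCCl
Why: Regioselective O-alkylation of a catechol dianion; the C7′ oxide is a vinylogous carboxylate conjugated with the C4′ ketone and is weakly nucleophilic, so the single equivalent of alkylating agent should react at the non-conjugated C6′ oxide. The same principle governs alkylation of 3,4-dihydroxybenzaldehyde at O3 through its dianion.

Step 5
Reactants: 7 3,5-dibromoanisole (1,3-dibromo-5-methoxybenzene)
Product: 8 (2,6-dibromo-4-methoxyphenyl)trimethylsilane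
Conditions: LiN(iPr)2 (1.1 equiv), Me3SiCl (2 equiv, present from the start), THF, −78 °C
Reagents that add atoms: chlorotrimethylsilane C[Si](C)(C)Cl
Why: Deprotonation by LiN(iPr)2 at the most acidic ring position, the one flanked by both bromines, with in situ silylation so that the aryllithium is trapped before it can lose LiBr. The product is symmetrical, so the later coupling has no regiochemical question.

Step 6
Reactants: 6 7-hydroxy-6-(methoxymethoxy)-2,2,5-trimethylchroman-4-one; 8 (2,6-dibromo-4-methoxyphenyl)trimethylsilane
Product: 9 7-[3-bromo-5-methoxy-2-(trimethylsilyl)phenoxy]-6-(methoxymethoxy)-2,2,5-trimethylchroman-4-one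
Conditions: CuI (20 mol%), N,N-dimethylglycine hydrochloride (40 mol%), Cs2CO3, 1,4-dioxane, 100 °C; 8 (2.5 equiv)
Reagents that add atoms: none
Why: Ullmann-type diaryl ether synthesis with an amino acid ligand on copper; each bromine of 8 has a single ortho substituent. Phenol 6 is the limiting partner and the excess of symmetrical 8, which can be recovered, should suppress double coupling.

Step 7
Reactants: 9 7-[3-bromo-5-methoxy-2-(trimethylsilyl)phenoxy]-6-(methoxymethoxy)-2,2,5-trimethylchroman-4-one
Product: 11 7-[3-hydroxy-5-methoxy-2-(trimethylsilyl)phenoxy]-6-(methoxymethoxy)-2,2,5-trimethylchroman-4-one, via pinacol boronate 10 (not isolated)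
Conditions: Pd2(dba)3 (2.5 mol%), XPhos (10 mol%), B2pin2, KOAc, 1,4-dioxane, 90 °C; then H2O2 (30% aq), NaHCO3 (aq), THF, 0 °C → rt
Reagents that add atoms: hydrogen peroxide OO; bis(pinacolato)diboron CC1(C)OB(OC1(C)C)B1OC(C)(C)C(C)(C)O1 (boryl group of 10 only)
Why: Miyaura borylation with zerovalent palladium and a bulky biaryl phosphine suited to the ortho-silyl bromide, then peroxide oxidation of the aryl boronate by aryl shift from boron to oxygen. Ketone, methoxymethyl ether and aryl silane should tolerate both stages; the electron-rich silyl phenol 11 should be taken on at once.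

Step 8
Reactants: 11 7-[3-hydroxy-5-methoxy-2-(trimethylsilyl)phenoxy]-6-(methoxymethoxy)-2,2,5-trimethylchroman-4-one
Product: 12 5-methoxy-3-{[6-(methoxymethoxy)-2,2,5-trimethyl-4-oxochroman-7-yl]oxy}-2-(trimethylsilyl)phenyl trifluoromethanesulfonate
Conditions: Tf2O, pyridine, CH2Cl2, −20 → 0 °C
Reagents that add atoms: trifluoromethanesulfonic anhydride O=S(=O)(OS(=O)(=O)C(F)(F)F)C(F)(F)F
Why: O-Sulfonylation of the phenol, the standard last step in making ortho-silylaryl triflates. The amine base keeps the medium non-acidic, which protects the electron-rich C–Si bond from protodesilylation.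

Step 9
Reactants: 12 5-methoxy-3-{[6-(methoxymethoxy)-2,2,5-trimethyl-4-oxochroman-7-yl]oxy}-2-(trimethylsilyl)phenyl trifluoromethanesulfonate; 13 1,1-dimethoxyethene
Product: 15 6-(methoxymethoxy)-2,2,5-trimethyl-7-[(4,8,8-trimethoxybicyclo[4.2.0]octa-1,3,5-trien-2-yl)oxy]chroman-4-one, via aryne 14 (not isolated)
Conditions: CsF (3 equiv), 13 (5 equiv), MeCN, 0 °C → rt
Reagents that add atoms: none
Why: Fluoride attacks silicon and triflate leaves from the neighbouring carbon, releasing aryne 14 (the C1≡C11a bond of ring A) at room temperature. The electron-rich CH2 of 13 should add to C1, the aryne carbon remote from the aryloxy group, because the aryl anion then formed at C11a is stabilised inductively by the adjacent C4a–O bond; this anion closes on the dimethoxycarbenium carbon. The four-membered ring is thus closed by a stepwise polar (2+2) addition whose second bond forms by 4-exo-trig attack of the aryl anion on the oxocarbenium ion. The closest known reaction type is the (2+2) cycloaddition of 3-alkoxyarynes from silyl triflates with ketene acetals, which gives benzocyclobutenone acetals with the acetal carbon next to the alkoxy group. No stereocentre is formed, since the new sp3 carbons are a CH2 and an acetal carbon with two identical methoxy groups. The selectivity needed is regiochemical (acetal carbon on C11a, CH2 on C1) and is secured by the C4a aryloxy group; the methoxy group is meta to one aryne carbon and para to the other and should have little say. The excess of 13 is meant to outrun capture of the aryne by the neighbouring methoxymethyl oxygen or by the solvent; ketone, acetal-type ether and methyl ether are inert to CsF.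

Step 10
Reactants: 15 6-(methoxymethoxy)-2,2,5-trimethyl-7-[(4,8,8-trimethoxybicyclo[4.2.0]octa-1,3,5-trien-2-yl)oxy]chroman-4-one
Product: 17 4,8,8-trimethoxy-2-{[6-(methoxymethoxy)-2,2,5-trimethyl-4-oxochroman-7-yl]oxy}bicyclo[4.2.0]octa-1,3,5-triene-3-carbaldehyde, via dilithio species 16 (not isolated)
Conditions: LiN(iPr)2 (1.1 equiv), THF, −78 °C; s-BuLi (2.3 equiv), TMEDA, −78 → −40 °C; DMF, −78 °C → rt; aq NH4Cl
Reagents that add atoms: N,N-dimethylformamide CN(C)C=O
Why: Directed ortho-metalation and formylation; LiN(iPr)2 first turns the chromanone into its lithium enolate, which shields the ketone from the alkyllithium and by its charge lowers the acidity of the ring B protons (one equivalent of s-BuLi is used up by the liberated amine). s-BuLi/TMEDA should then remove the ring A proton flanked by the methoxy and aryloxy oxygens, the classical cooperative site of a 1,3-dialkoxybenzene, whereas C2 has only one oxygen neighbour. DMF gives the C4 aldehyde and work-up returns the ketone.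

Step 11
Reactants: 17 4,8,8-trimethoxy-2-{[6-(methoxymethoxy)-2,2,5-trimethyl-4-oxochroman-7-yl]oxy}bicyclo[4.2.0]octa-1,3,5-triene-3-carbaldehyde
Product: 18 2-[(6-hydroxy-2,2,5-trimethyl-4-oxochroman-7-yl)oxy]-4-methoxy-8-oxobicyclo[4.2.0]octa-1,3,5-triene-3-carbaldehyde
Conditions: HCl (3 M aq), THF, 45 °C
Reagents that add atoms: water O
Why: Acid hydrolysis of two acetals in one operation: the dimethyl acetal gives the strained ketone and the methoxymethyl ether gives the C6′ phenol. Benzocyclobutenones tolerate aqueous acid, and no phenoxide is formed, so aryl migration between the ring B oxygens is not expected.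

Step 12
Reactants: 18 2-[(6-hydroxy-2,2,5-trimethyl-4-oxochroman-7-yl)oxy]-4-methoxy-8-oxobicyclo[4.2.0]octa-1,3,5-triene-3-carbaldehyde
Product: 20 3-O-methylmollicellin B (21 with OCH3 at C3 in place of OH), via quinoid ketene 19 (not isolated)
Conditions: hν (λ > 300 nm; Pyrex), degassed benzene (1 mM), rt
Reagents that add atoms: none
Why: Photochemical electrocyclic opening of the benzocyclobutenone to the ortho-quinoid ketene 19, a known process that gives ortho-toluates when a hydroxyl compound is present. The C6′ hydroxyl should add to the ketene carbon to close the seven-membered lactone, and the trienol then tautomerises so that the exocyclic CH2 becomes the C1 methyl group and ring A is aromatic again. The neutral medium and high dilution are meant to exclude aryl migration and intermolecular capture.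

Step 13
Reactants: 20 3-O-methylmollicellin B
Product: 21 mollicellin B
Conditions: BCl3 (3 equiv), CH2Cl2, −78 → 0 °C; aq NaHCO3
Reagents that add atoms: none
Why: Chelation-controlled ether cleavage; BCl3 binds between the aldehyde oxygen and the ortho methoxy oxygen and should cleave only that methyl ether. The lactone, the chromanone and the ring D ether should survive at low temperature.

## Compound list

1 | orcinol (5-methylbenzene-1,3-diol) | Cc1cc(O)cc(O)c1 | starting material
2 | 2,4-dihydroxy-6-methylbenzaldehyde | Cc1cc(O)cc(O)c1C=O | intermediate
3 | 6-methylbenzene-1,2,4-triol | Cc1cc(O)cc(O)c1O | intermediate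
4 | 3-methylbut-2-enoic acid | CC(C)=CC(=O)O | starting material
5 | 6,7-dihydroxy-2,2,5-trimethylchroman-4-one | CC1(C)CC(=O)c2c(C)c(O)c(O)cc2O1 | intermediate
6 | 7-hydroxy-6-(methoxymethoxy)-2,2,5-trimethylchroman-4-one | COCOc1c(O)cc2OC(C)(C)CC(=O)c2c1C | intermediate
7 | 3,5-dibromoanisole (1,3-dibromo-5-methoxybenzene) | COc1cc(Br)cc(Br)c1 | starting material
8 | (2,6-dibromo-4-methoxyphenyl)trimethylsilane | COc1cc(Br)c([Si](C)(C)C)c(Br)c1 | intermediate
9 | 7-[3-bromo-5-methoxy-2-(trimethylsilyl)phenoxy]-6-(methoxymethoxy)-2,2,5-trimethylchroman-4-one | COc1cc(Br)c([Si](C)(C)C)c(Oc2cc3OC(C)(C)CC(=O)c3c(C)c2OCOC)c1 | intermediate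
10 | 7-[5-methoxy-3-(4,4,5,5-tetramethyl-1,3,2-dioxaborolan-2-yl)-2-(trimethylsilyl)phenoxy]-6-(methoxymethoxy)-2,2,5-trimethylchroman-4-one | COc1cc(B2OC(C)(C)C(C)(C)O2)c([Si](C)(C)C)c(Oc2cc3OC(C)(C)CC(=O)c3c(C)c2OCOC)c1 | intermediate (not isolated)
11 | 7-[3-hydroxy-5-methoxy-2-(trimethylsilyl)phenoxy]-6-(methoxymethoxy)-2,2,5-trimethylchroman-4-one | COc1cc(O)c([Si](C)(C)C)c(Oc2cc3OC(C)(C)CC(=O)c3c(C)c2OCOC)c1 | intermediate
12 | 5-methoxy-3-{[6-(methoxymethoxy)-2,2,5-trimethyl-4-oxochroman-7-yl]oxy}-2-(trimethylsilyl)phenyl trifluoromethanesulfonate | COc1cc(OS(=O)(=O)C(F)(F)F)c([Si](C)(C)C)c(Oc2cc3OC(C)(C)CC(=O)c3c(C)c2OCOC)c1 | intermediate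
13 | 1,1-dimethoxyethene | C=C(OC)OC | starting material
14 | 7-[(5-methoxy-2,3-didehydrophenyl)oxy]-6-(methoxymethoxy)-2,2,5-trimethylchroman-4-one (aryne) | COC1=CC#CC(Oc2cc3OC(C)(C)CC(=O)c3c(C)c2OCOC)=C1 | intermediate (not isolated)
15 | 6-(methoxymethoxy)-2,2,5-trimethyl-7-[(4,8,8-trimethoxybicyclo[4.2.0]octa-1,3,5-trien-2-yl)oxy]chroman-4-one | COc1cc2CC(OC)(OC)c2c(Oc2cc3OC(C)(C)CC(=O)c3c(C)c2OCOC)c1 | intermediate
16 | dilithio derivative of 15 (lithium enolate of the chromanone and aryllithium at the future C4) | COc1cc2CC(OC)(OC)c2c(Oc2cc3OC(C)(C)C=C(O[Li])c3c(C)c2OCOC)c1[Li] | intermediate (not isolated)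
17 | 4,8,8-trimethoxy-2-{[6-(methoxymethoxy)-2,2,5-trimethyl-4-oxochroman-7-yl]oxy}bicyclo[4.2.0]octa-1,3,5-triene-3-carbaldehyde | COc1cc2CC(OC)(OC)c2c(Oc2cc3OC(C)(C)CC(=O)c3c(C)c2OCOC)c1C=O | intermediate
18 | 2-[(6-hydroxy-2,2,5-trimethyl-4-oxochroman-7-yl)oxy]-4-methoxy-8-oxobicyclo[4.2.0]octa-1,3,5-triene-3-carbaldehyde | COc1cc2CC(=O)c2c(Oc2cc3OC(C)(C)CC(=O)c3c(C)c2O)c1C=O | intermediate
19 | ortho-quinoid ketene from 18 (exocyclic CH2 on the future C1 and C=C=O on the future C11a) | C=C1C=C(OC)C(C=O)=C(Oc2cc3OC(C)(C)CC(=O)c3c(C)c2O)C1=C=O | intermediate (not isolated)
20 | 3-O-methylmollicellin B | Cc1cc(OC)c(C=O)c2c1C(=O)Oc1c(cc3c(c1C)C(=O)CC(C)(C)O3)O2 | intermediate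
21 | mollicellin B | Cc1cc(O)c(C=O)c2c1C(=O)Oc1c(cc3c(c1C)C(=O)CC(C)(C)O3)O2 | target

## Step count and least certain steps

Total step count: 13. Longest linear sequence: 12 steps (from 1 through steps 1–4 and 6–13); the ring A branch adds step 5.

**Step 9 (key step).**
- What may go wrong: the bulky aryloxy group beside C11a may slow ring closure, so the aryl anion is protonated by the solvent before it reaches the oxocarbenium carbon, leaving an open-chain adduct. Other risks are capture of the aryne by the neighbouring methoxymethyl oxygen of ring B, oligomerisation of the ketene acetal, and partial addition in the reverse orientation if the inductive bias of the aryloxy group proves weaker than assumed.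
- Fallback: this way uses no aryne, sets out from 9 and returns at 20, and it passes through F1 and F2 and F3 and F4 in that order. Suzuki–Miyaura methylation of 9 (trimethylboroxine, PdCl2(dppf), K2CO3, dioxane/H2O, 90 °C) would give 7-[5-methoxy-3-methyl-2-(trimethylsilyl)phenoxy]-6-(methoxymethoxy)-2,2,5-trimethylchroman-4-one F1 as the first new compound. Lithiation and formylation of F1 as in step 10 would give 6-methoxy-2-{[6-(methoxymethoxy)-2,2,5-trimethyl-4-oxochroman-7-yl]oxy}-4-methyl-3-(trimethylsilyl)benzaldehyde F2 with silicon still in place. Ipso-iododesilylation of F2 with ICl (CH2Cl2, 0 °C) would give 3-iodo-6-methoxy-2-{[6-(methoxymethoxy)-2,2,5-trimethyl-4-oxochroman-7-yl]oxy}-4-methylbenzaldehyde F3 by attack at the carbon para to the methoxy group. Aqueous HCl in THF would free the phenol of F3 and give 2-[(6-hydroxy-2,2,5-trimethyl-4-oxochroman-7-yl)oxy]-3-iodo-6-methoxy-4-methylbenzaldehyde F4 as the cyclisation substrate. Carbonylative lactonisation of F4 (Pd(OAc)2, Xantphos, CO 1 atm, Et3N, toluene, 80 °C) would then close ring C to 20.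

**Step 6.**
- What may go wrong: slow coupling, because the bromide is next to the silyl group and the phenoxide of 6 is conjugated with the ketone and weakly nucleophilic. At the temperature then needed, base-induced loss of the silyl group from a ring that still has two bromines, or a second coupling, may take over.
- Fallback: this way sets out from 8 and returns at 9, and it passes through F5 as its only new compound. Bromine–lithium exchange on 8 with one equivalent of n-BuLi (THF, −78 °C), then B(OiPr)3 and acidic work-up, would give [3-bromo-5-methoxy-2-(trimethylsilyl)phenyl]boronic acid F5 as the ring A partner. Chan–Lam coupling of F5 with 6 (Cu(OAc)2, pyridine, 4 Å molecular sieves, CH2Cl2, air, rt) would form the ether oxidatively at room temperature and give 9.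

**Step 10.**
- What may go wrong: at the temperature needed for ring lithiation the chromanone enolate may eliminate the aryloxide (opening of ring D), and the resulting enone would add alkyllithium. Lithiation may also be incomplete or go to C8′ of ring B, which likewise lies between two oxygens, or to the C5′ methyl group.
- Fallback: this way sets out from 15 and returns at 17, and it passes through F6 and F7 in that order. NaBH4 (MeOH/THF, 0 °C) would reduce the ketone of 15 to racemic 6-(methoxymethoxy)-2,2,5-trimethyl-7-[(4,8,8-trimethoxybicyclo[4.2.0]octa-1,3,5-trien-2-yl)oxy]chroman-4-ol F6 whose alkoxide has no β-elimination path. Treatment of F6 with s-BuLi/TMEDA (2.2 equiv) and then DMF would give racemic 2-{[4-hydroxy-6-(methoxymethoxy)-2,2,5-trimethylchroman-7-yl]oxy}-4,8,8-trimethoxybicyclo[4.2.0]octa-1,3,5-triene-3-carbaldehyde F7 by the same ring A metalation. Oxidation of F7 with Dess–Martin periodinane (CH2Cl2, NaHCO3, rt) would restore the ketone and give 17.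

**Step 12.**
- What may go wrong: the chromanone and the aryl aldehyde absorb in the same region, so the four-membered ring may open inefficiently; reversible photoenolisation of the chromanone through its ortho methyl group may drain the light, or the excited aldehyde may abstract hydrogen from the ortho methoxy group. The ketene may also reclose or be captured between molecules before the hindered phenol reaches it.
- Fallback: this way uses no light, sets out from 17 and returns at 20, and it passes through F8 and F9 and F10 in that order. Mild hydrolysis of the dimethyl acetal only (pyridinium p-toluenesulfonate, acetone/H2O, rt) would give 4-methoxy-2-{[6-(methoxymethoxy)-2,2,5-trimethyl-4-oxochroman-7-yl]oxy}-8-oxobicyclo[4.2.0]octa-1,3,5-triene-3-carbaldehyde F8 with the phenol still protected. Hydroxide cleavage of the strained ketone of F8 (NaOH, THF/H2O, rt), with the benzylic carbon as the leaving group as in the known opening of benzocyclobutenone to ortho-toluic acid, would give 3-formyl-4-methoxy-2-{[6-(methoxymethoxy)-2,2,5-trimethyl-4-oxochroman-7-yl]oxy}-6-methylbenzoic acid F9 as the open acid. Aqueous HCl in THF would remove the methoxymethyl group of F9 and give 3-formyl-2-[(6-hydroxy-2,2,5-trimethyl-4-oxochroman-7-yl)oxy]-4-methoxy-6-methylbenzoic acid F10 as the hydroxy acid. Lactonisation of F10 with dicyclohexylcarbodiimide (CH2Cl2, rt), the classical depsidone closure, would give 20.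

**Step 4.**
- What may go wrong: alkylation at the C7′ oxygen or at both oxygens if the dianion is not fully formed, since the monoanion reacts at the conjugated oxygen; the methyl group beside O6′ also slows the wanted alkylation.
- Fallback: this way sets out from 5 and returns at 6, and it passes through F11 and F12 in that order. Monobenzylation at the more acidic C7′ hydroxyl (BnBr 1.05 equiv, KHCO3, DMF, 40 °C) would give 7-(benzyloxy)-6-hydroxy-2,2,5-trimethylchroman-4-one F11 as the mono-ether. Alkylation of F11 with MOMCl and iPr2NEt (CH2Cl2, rt) would give 7-(benzyloxy)-6-(methoxymethoxy)-2,2,5-trimethylchroman-4-one F12 with both oxygens differentiated. Hydrogenolysis of F12 (H2, Pd/C, EtOAc, rt) would give 6.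

## Further compounds

F1 | step 9 | 7-[5-methoxy-3-methyl-2-(trimethylsilyl)phenoxy]-6-(methoxymethoxy)-2,2,5-trimethylchroman-4-one | COc1cc(C)c([Si](C)(C)C)c(Oc2cc3OC(C)(C)CC(=O)c3c(C)c2OCOC)c1
F2 | step 9 | 6-methoxy-2-{[6-(methoxymethoxy)-2,2,5-trimethyl-4-oxochroman-7-yl]oxy}-4-methyl-3-(trimethylsilyl)benzaldehyde | COc1cc(C)c([Si](C)(C)C)c(Oc2cc3OC(C)(C)CC(=O)c3c(C)c2OCOC)c1C=O
F3 | step 9 | 3-iodo-6-methoxy-2-{[6-(methoxymethoxy)-2,2,5-trimethyl-4-oxochroman-7-yl]oxy}-4-methylbenzaldehyde | COc1cc(C)c(I)c(Oc2cc3OC(C)(C)CC(=O)c3c(C)c2OCOC)c1C=O
F4 | step 9 | 2-[(6-hydroxy-2,2,5-trimethyl-4-oxochroman-7-yl)oxy]-3-iodo-6-methoxy-4-methylbenzaldehyde | COc1cc(C)c(I)c(Oc2cc3OC(C)(C)CC(=O)c3c(C)c2O)c1C=O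
F5 | step 6 | [3-bromo-5-methoxy-2-(trimethylsilyl)phenyl]boronic acid | COc1cc(Br)c([Si](C)(C)C)c(B(O)O)c1
F6 | step 10 | 6-(methoxymethoxy)-2,2,5-trimethyl-7-[(4,8,8-trimethoxybicyclo[4.2.0]octa-1,3,5-trien-2-yl)oxy]chroman-4-ol (racemic) | COc1cc2CC(OC)(OC)c2c(Oc2cc3OC(C)(C)CC(O)c3c(C)c2OCOC)c1
F7 | step 10 | 2-{[4-hydroxy-6-(methoxymethoxy)-2,2,5-trimethylchroman-7-yl]oxy}-4,8,8-trimethoxybicyclo[4.2.0]octa-1,3,5-triene-3-carbaldehyde (racemic) | COc1cc2CC(OC)(OC)c2c(Oc2cc3OC(C)(C)CC(O)c3c(C)c2OCOC)c1C=O
F8 | step 12 | 4-methoxy-2-{[6-(methoxymethoxy)-2,2,5-trimethyl-4-oxochroman-7-yl]oxy}-8-oxobicyclo[4.2.0]octa-1,3,5-triene-3-carbaldehyde | COc1cc2CC(=O)c2c(Oc2cc3OC(C)(C)CC(=O)c3c(C)c2OCOC)c1C=O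
F9 | step 12 | 3-formyl-4-methoxy-2-{[6-(methoxymethoxy)-2,2,5-trimethyl-4-oxochroman-7-yl]oxy}-6-methylbenzoic acid | Cc1cc(OC)c(C=O)c(Oc2cc3OC(C)(C)CC(=O)c3c(C)c2OCOC)c1C(=O)O
F10 | step 12 | 3-formyl-2-[(6-hydroxy-2,2,5-trimethyl-4-oxochroman-7-yl)oxy]-4-methoxy-6-methylbenzoic acid | Cc1cc(OC)c(C=O)c(Oc2cc3OC(C)(C)CC(=O)c3c(C)c2O)c1C(=O)O
F11 | step 4 | 7-(benzyloxy)-6-hydroxy-2,2,5-trimethylchroman-4-one | CC1(C)CC(=O)c2c(C)c(O)c(OCc3ccccc3)cc2O1
F12 | step 4 | 7-(benzyloxy)-6-(methoxymethoxy)-2,2,5-trimethylchroman-4-one | CC1(C)CC(=O)c2c(C)c(OCOC)c(OCc3ccccc3)cc2O1
A1 | alternative 1 | 7-hydroxy-3-methoxy-1,9-dimethyl-11-oxo-11H-dibenzo[b,e][1,4]dioxepine-4-carbaldehyde | Cc1cc(OC)c(C=O)c2c1C(=O)Oc1c(C)cc(O)cc1O2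
A2 | alternative 1 | 3-formyl-2-(3-hydroxy-5-methylphenoxy)-4-methoxy-6-methylbenzoic acid | Cc1cc(O)cc(Oc2c(C=O)c(OC)cc(C)c2C(=O)O)c1
A3 | alternative 2 | methyl 2-(2,5-dihydroxy-3-methylphenoxy)-4-methoxy-6-methylbenzoate | COC(=O)c1c(C)cc(OC)cc1Oc1cc(O)cc(C)c1O
A4 | alternative 2 | methyl 2-{[4-hydroxy-3-oxo-4-(prop-1-en-2-yl)cyclobut-1-en-1-yl]oxy}-4-methoxy-6-methylbenzoate | COC(=O)c1c(C)cc(OC)cc1OC1=CC(=O)C1(O)C(C)=C
A5 | alternative 3 | 7-(benzyloxy)-2,2,5-trimethylchroman | Cc1cc(OCc2ccccc2)cc2OC(C)(C)CCc12
A6 | alternative 3 | 5-(benzyloxy)-2-(hydroxymethyl)-3-methylphenol | Cc1cc(OCc2ccccc2)cc(O)c1CO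
A7 | alternative 3 | 2-methylpropene | CC(C)=C
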